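**Assumptions:** geraniol and (2E,6E)-farnesol are bought as single geometric isomers. The chiral IDPi acid is a preparable catalyst, so its synthesis is not counted.

## Retrosynthetic overview
1. Target 11 ⇒ (TBS removal) ⇒ C12–C13 sp3–allyl bond. Partners are a γ-oxido Grignard from iodide 5 (C10, carries both stereocentres) and allylic bromide 9 (C15, from farnesol; all three E-alkenes are bought, none is made).
2. 5 ⇒ diol 4 ⇒ trans-fused bicyclic dioxasilinane 3.
3. Key step: 3 ⇒ achiral, acyclic geranyl silanol 2 by catalytic asymmetric proton-initiated cation–olefin cyclisation. The tethered Si–OH acts as intramolecular "water", sets both stereocentres and stops the cascade at one carbocycle.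
4. Ring order: the cyclohexane and a sacrificial 1,3,2-dioxasilinane form together in step 2. The heterocycle is deleted in step 3.
5. Avoided: a resolved cyclogeranyl/ionone ring with the carbinol made by epoxidation–LiAlH4 or MeLi, joined by sulfone alkylation.

## Route

**Step 1**
Reactants: 1 geraniol
Product: 2 di-tert-butyl{[(2E)-3,7-dimethylocta-2,6-dien-1-yl]oxy}silanol
Conditions: t-Bu2Si(OTf)2 (1.1 equiv), pyridine, CH2Cl2, −78 → 0 °C; then sat. aq NaHCO3
Reagents that add atoms: di-tert-butylsilyl bis(triflate), CC(C)(C)[Si](OS(=O)(=O)C(F)(F)F)(OS(=O)(=O)C(F)(F)F)C(C)(C)C; water, O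
Why: O-silylation followed by hydrolysis of the remaining hindered Si–OTf gives a non-condensing di-tert-butylsilanol tether, whose OH oxygen becomes the tertiary carbinol oxygen of the target.

**Step 2 (key step)**
Reactants: 2
Product: 3 (4aR,8aS)-2,2-di-tert-butyl-5,5,8a-trimethylhexahydro-4H-benzo[d][1,3,2]dioxasiline (trans-fused; 4a-H and 8a-CH3 anti)
Conditions: confined BINOL-derived imidodiphosphorimidate (IDPi) acid, 5 mol % (the antipode that gives the (−)-ambroxide sense), (CF3)3COH, 0 °C, 24–48 h
Reagents that add atoms: none (cycloisomerisation)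
Why: Proposed new method: the confined chiral acid in a perfluorinated alcohol protonates the more electron-rich C6=C7 alkene (C2=C3 is inductively deactivated by the allylic O–Si), the chain reacts through one enantiotopic chair fold inside the chiral anion, C2 attacks the incipient tertiary cation while the H-bonded Si–OH adds to C3 from the opposite face (concerted Stork–Eschenmoser anti addition to an E-alkene, so the side arm and O end up trans) and returns its proton to the anion for turnover; the closest known reaction types are the IDPi/fluoroalcohol asymmetric cyclisation of homofarnesol to ambroxide (OH terminator), racemic acid- or Hg(II)-induced cyclisation of geranyl esters with acyloxy capture, and di-tert-butylsilanol tethers trapping mercurinium or iodonium ions of allylic alcohols.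

**Step 3**
Reactants: 3
Product: 4 (1S,2R)-2-(hydroxymethyl)-1,3,3-trimethylcyclohexan-1-ol (CH2OH and OH trans)
Conditions: TBAF (3 equiv), THF, 23 → 50 °C; recrystallise to upgrade er and remove any cis isomer arising from nerol
Reagents that add atoms: none
Why: Fluoride desilylation cleaves only Si–O bonds, so both C–O bonds and both stereocentres are untouched.

**Step 4**
Reactants: 4
Product: 5 (1S,2S)-2-(iodomethyl)-1,3,3-trimethylcyclohexan-1-ol
Conditions: I2, PPh3, imidazole, CH2Cl2, 0 → 23 °C
Reagents that add atoms: iodine, II
Why: Appel (Garegg–Samuelsson) iodination activates only the primary OH, the tertiary OH does not react, and closure to a trans-fused oxetane is too strained to compete.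

**Step 5**
Reactants: 6 (2E,6E)-farnesol
Product: 7 (2E,6E)-farnesyl tert-butyldimethylsilyl ether
Conditions: TBSCl, imidazole, DMF, 23 °C
Reagents that add atoms: TBSCl, CC(C)(C)[Si](C)(C)Cl
Why: Standard silyl protection masks the allylic OH against the oxidant, the bromination and the organometallic reagent.

**Step 6**
Reactants: 7
Product: 8 (2E,6E,10E)-12-[(tert-butyldimethylsilyl)oxy]-2,6,10-trimethyldodeca-2,6,10-trien-1-ol
Conditions: SeO2 (0.3 equiv), t-BuOOH, salicylic acid (10 mol %), CH2Cl2, 0 °C, stopped at partial conversion; then NaBH4, MeOH, 0 °C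
Reagents that add atoms: selenium dioxide, O=[Se]=O; tert-butyl hydroperoxide (terminal oxidant), CC(C)(C)OO
Why: Sharpless–Umbreit allylic oxidation (ene then [2,3]-shift) hydroxylates the (E)-methyl of the terminal isopropylidene, preserves the E geometry, and the borohydride returns any over-oxidised enal to 8.

**Step 7**
Reactants: 8
Product: 9 {[(2E,6E,10E)-12-bromo-3,7,11-trimethyldodeca-2,6,10-trien-1-yl]oxy}(tert-butyl)dimethylsilane
Conditions: CBr4, PPh3, CH2Cl2, −30 → 0 °C; used promptly
Reagents that add atoms: carbon tetrabromide, BrC(Br)(Br)Br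
Why: Appel bromination of a primary allylic alcohol proceeds by SN2 without allylic transposition or E/Z loss, and the TBS ether is inert.

**Step 8**
Reactants: 5 (1.3 equiv) and 9
Product: 10 (1S,2S)-2-[(3E,7E,11E)-13-(tert-butyldimethylsilyloxy)-3,7,11-trimethyltrideca-3,7,11-trien-1-yl]-1,3,3-trimethylcyclohexan-1-ol
Conditions: 5, t-BuLi (3.2 equiv), Et2O–pentane, −78 °C; MgBr2·OEt2; then 9, Li2CuCl4 (5–10 mol %), THF, −78 → 0 °C
Reagents that add atoms: none
Why: Deprotonation plus Bailey-type I/Li exchange gives a γ-oxido organometallic (a Normant-type reagent with no β-leaving group), and Kochi–Schlosser Cu-catalysed coupling attacks the primary α-carbon of the allylic bromide with retention of E geometry and without touching either stereocentre.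

**Step 9**
Reactants: 10
Product: 11 preluffariellolide A, (1S,2S)-2-[(3E,7E,11E)-13-hydroxy-3,7,11-trimethyltrideca-3,7,11-trien-1-yl]-1,3,3-trimethylcyclohexan-1-ol
Conditions: TBAF, THF, 0 → 23 °C
Reagents that add atoms: none
Why: Fluoride desilylation frees the allylic alcohol under non-acidic conditions, which leave the tertiary carbinol and the three alkenes intact.

## Compound list

| No. | Name | SMILES | Role |
|---|---|---|---|
| 1 | geraniol | CC(C)=CCC/C(C)=C/CO | starting material |
| 2 | geranyl di-tert-butylsilanol ether | CC(C)=CCC/C(C)=C/CO[Si](O)(C(C)(C)C)C(C)(C)C | intermediate |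
| 3 | (4aR,8aS)-trans-dioxasilinane | CC(C)(C)[Si]1(C(C)(C)C)OC[C@H]2C(C)(C)CCC[C@]2(C)O1 | intermediate |
| 4 | (1S,2R)-diol | OC[C@H]1C(C)(C)CCC[C@]1(C)O | intermediate |
| 5 | (1S,2S)-iodo alcohol | IC[C@H]1C(C)(C)CCC[C@]1(C)O | intermediate |
| 6 | (2E,6E)-farnesol | C/C(=C\CO)CC/C=C(\C)CCC=C(C)C | starting material |
| 7 | farnesyl TBS ether | C/C(=C\CO[Si](C)(C)C(C)(C)C)CC/C=C(\C)CCC=C(C)C | intermediate |
| 8 | (E)-12-hydroxyfarnesyl TBS ether | C/C(=C\CO[Si](C)(C)C(C)(C)C)CC/C=C(\C)CC/C=C(\C)CO | intermediate |
| 9 | (E)-12-bromofarnesyl TBS ether | C/C(=C\CO[Si](C)(C)C(C)(C)C)CC/C=C(\C)CC/C=C(\C)CBr | intermediate |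
| 10 | O-TBS preluffariellolide A | C/C(=C\CO[Si](C)(C)C(C)(C)C)CC/C=C(\C)CC/C=C(\C)CC[C@H]1C(C)(C)CCC[C@]1(C)O | intermediate |
| 11 | preluffariellolide A | C/C(=C\CO)CC/C=C(\C)CC/C=C(\C)CC[C@H]1C(C)(C)CCC[C@]1(C)O | target |

## Totals
- **Total steps:** 9
- **Longest linear sequence:** 6 (steps 1, 2, 3, 4, 8, 9)

## Steps most likely to fail
1. **Step 2.** Risks are low er, poor fit of the bulky silanol in the catalyst pocket, direct hydroalkoxylation of C2=C3, and elimination to cyclogeranyl alkenes.
   Fallback (substrate control instead of catalyst control): Sharpless AD of the 6,7-alkene of a geranyl ester, conversion to the (S)-6,7-epoxide and installation of the same silanol. Lewis-acid epoxide-initiated cyclisation then gives 3 bearing an equatorial 6-OH, and Barton–McCombie deoxygenation removes it.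
2. **Step 8.** Risks are SN2′ attack at C10, homocoupling, and a sluggish hindered nucleophile.
   Fallback (change the nucleophile type): convert 5 to the phenyl sulfone with PhSO2Na. Alkylate its O,C-dianion with 9, which is strictly α-selective, then remove the sulfone reductively with Na/Hg or Mg/MeOH.
3. **Step 6.** Risks are modest yield and some internal allylic oxidation.
   Fallback (build C12 instead of oxidising it): van Tamelen terminal bromohydrin and epoxide formation on 7, then periodate cleavage to the trisnor aldehyde. E-selective Wittig reaction with Ph3P=C(CH3)CO2Et followed by DIBAL-H gives 8.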